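The target in these flasks is made from starting material and lost to it again, so I asked how high it climbs and when it tops out.

| flask | starting material | reagent in the second phase | remark | time | volume of the second phase over the first |
|---|---|---|---|---|---|
| larch | 0.050 M | 0.050 M | run made earlier |  |  |
| alder | 0.050 M | 0.075 M | run made earlier |  |  |
| elm | 0.025 M | 0.10 M | run made earlier |  |  |
| flask | 0.050 M | 0.100 M |  | 40 h | 1.0 |

| run | time / h | target / % |
|---|---|---|
| larch | 2.00 | 12.3 |
| larch | 3.00 | 15.4 |
| larch | 6.00 | 18.7 |
| larch | 12.0 | 17.9 |
| larch | 20.0 | 15.1 |
| larch | 40.0 | 9.8 |
| alder | 2.00 | 17.7 |
| alder | 3.00 | 22.4 |
| alder | 6.00 | 27.4 |
| alder | 12.0 | 26.2 |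
| alder | 20.0 | 20.7 |
| alder | 40.0 | 12.8 |
| elm | 2.00 | 25.4 |
| elm | 4.00 | 37.5 |
| elm | 8.00 | 45.0 |
| elm | 20.0 | 37.6 |
| elm | 40.0 | 26.7 |

(readings scatter by 0.5 percentage points)

- percent here means starting material units held: one side product counts as two
- in the second phase: reagent in the second phase; everything else is in the first
- charges count per volume of the first phase; a concentration in a rate is the amount of a species over the volume of its own phase; every rate counts per litre of the first phase
- the analysis behind the earlier runs scatters by 0.5 percentage points, standard deviation
- steps under discussion: reagent in the reaction phase <-> reagent in the second phase; starting material + reagent in the reaction phase <-> target; starting material + target -> side product; starting material -> decomposition product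
- the earlier runs hold the two phases in the same ratio of volumes as the flask asked about

1. the moment within 40 h at which there is most target
2. the amount of target, in percent of the starting material charged, at that time

I took the transfer between the phases as settled, so that c(reagent), meaning reagent in the reaction phase, rose with the charge. Making target carries c(starting material) and c(reagent); the side step carries c(starting material) and c(target); the way back from target carries c(target) but no c(starting material). Target tops out where making equals the two losses, so where c(starting material) runs the same course, the top of c(target) stands at a fixed multiple of c(reagent). My bench rule followed: at one charge of starting material, the peak c(target) over the reagent charged stays constant. I read this ratio from the highest readings: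

larch: 18.7% × 0.050 M / 0.050 M = 0.187

alder: 27.4% × 0.050 M / 0.075 M = 0.183

elm: 45.0% × 0.025 M / 0.10 M = 0.113

Larch and alder agreed, so I kept their mean, the peak number g = 0.185, but elm reached 0.604 of larch's value. Elm charged half of larch's starting material, and the way back from target holds no c(starting material), so I drew the border there. The flask charged 0.050 M, like larch, though 1.33 times alder's reagent, so I reckoned:

0.185 × 0.100 M / 0.050 M = 37.0%

I expected this near 6.00 h, where larch and alder read highest. The forecast gave 35% at 6.5 h, a little below my figure, adding: “Slow reversion then erodes target after the peak.”

The flask gave 34.1% at 6.94 h.

    reagent in the reaction phase ⇌ reagent in the second phase, rate k1*([reagent in the reaction phase] - [reagent in the second phase]/K1) per volume of the first phase (partition coefficient = 1.70, kL = 16.0 /h)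
    starting material + reagent in the reaction phase ⇌ target (K = 57.0 /M, k = 5.10 /M/h)
    starting material + target → side product (k = 3.20 /M/h)
    starting material → decomposition product (k = 0.00110 /h)

In the flask, the transfer had 99.2% of its turnover up to 40 h behind it by 8.00 h, and reagent in the reaction phase went from 0.0295 M at 4.00 h to 0.0279 M at the peak. Target formation passed its turnover midpoint at 1.98 h, and side product formation at 8.84 h. The flask's own g was 0.171, which left it 2.9 percentage points below my figure.

For the neighbour flask with 0.013 M of starting material, g gives 142%, more than was charged, and that charge lies below elm's. The computed best there was 52.3%.

The readings are simulated with made-up constants; noise was put on by code.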